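Ring A is cut at C8–C7 and C6–C5, which removes C6–C7 as an acetyl unit and leaves a 4-pyranone. The pyranone is cut at O1–C2 and C4–C4a; C3–C4 and C2–C3 go back to CO2 and an aryl aldehyde, and the ring B prenyl to an aryl bromide.
Enabling feature: in ring A (C4a, C5, C6, C7, C8, C8a) the prenyl group is on C8, the neighbour of C8a and so of O1. C8 with its prenyl is therefore the side-chain CH2 of a 2-alkyl-4-pyranone-3-carboxylate, C5 is the ester carbon, and only C6–C7 is missing.
Forward: ring B is bought as an arene and dressed; ring C is closed by C-acylation of a prenylated acetoacetate followed by 6-endo-dig oxa-Michael addition; ring A is annulated last by lateral acylation and Claisen closure.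
Stereochemistry: none to set; the target has no stereocentre and both alkenes end in CMe2.

Key step: step 10

Remark: the ring B phenol is carried as a triisopropylsilyl ether, chosen to outlast n-BuLi, amide bases and methoxide and to leave with fluoride without acid; 3-bromo-4,5-dihydroxybenzaldehyde is taken as purchasable.
Abbreviation: Ar = 4-methoxy-3-(3-methylbut-2-enyl)-5-[tri(propan-2-yl)silyloxy]phenyl.

Step 1
Reactants: 1 methyl acetoacetate; 2 prenyl bromide (1-bromo-3-methylbut-2-ene)
Product: 4 methyl 7-methyl-3-oxooct-6-enoate, via acetoacetate dianion 3 (not isolated)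
Conditions: NaH (1.1 equiv), THF, 0 °C; n-BuLi (1.05 equiv), 0 °C; 2 (1.0 equiv), 0 °C to rt; 1 M HCl
Reagents that add atoms: none
Why: γ-alkylation of the acetoacetate dianion, in which the more basic terminal carbanion displaces the primary allylic bromide at its CH2 (SN2), so the prenyl unit ends on C4 of the keto ester.

Step 2
Reactants: 5 3-bromo-4,5-dihydroxybenzaldehyde
Product: 6 3-bromo-5-hydroxy-4-methoxybenzaldehyde
Conditions: MeI (1.1 equiv), Li2CO3 (1.2 equiv), DMF, 40 °C
Reagents that add atoms: iodomethane, CI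
Why: Williamson etherification under a weak base, in which only the 4-OH (para to the formyl group, ortho to bromine) is acidic enough to be ionized, as in the 4-O-selective alkylation of protocatechualdehydes.

Step 3
Reactants: 6 3-bromo-5-hydroxy-4-methoxybenzaldehyde
Product: 7 3-bromo-4-methoxy-5-[tri(propan-2-yl)silyloxy]benzaldehyde
Conditions: i-Pr3SiCl (1.2 equiv), imidazole (2.5 equiv), DMF, rt
Reagents that add atoms: chlorotri(propan-2-yl)silane, CC(C)[Si](Cl)(C(C)C)C(C)C
Why: imidazole-promoted O-silylation of the one remaining phenol, which has no competing nucleophilic site.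

Step 4
Reactants: 7 3-bromo-4-methoxy-5-[tri(propan-2-yl)silyloxy]benzaldehyde
Product: 8 [3-bromo-5-(dimethoxymethyl)-2-methoxyphenoxy]tri(propan-2-yl)silane
Conditions: HC(OMe)3 (3 equiv), p-TsOH·H2O (0.02 equiv), MeOH, rt; Et3N quench
Reagents that add atoms: trimethyl orthoformate, COC(OC)OC; methanol, CO
Why: acid-catalysed acetalization driven by the orthoformate as water scavenger, which masks the aldehyde against n-BuLi while the aryl silyl ether tolerates the trace of acid.

Step 5
Reactants: 8 [3-bromo-5-(dimethoxymethyl)-2-methoxyphenoxy]tri(propan-2-yl)silane; 2 prenyl bromide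
Product: 12 4-methoxy-3-(3-methylbut-2-enyl)-5-[tri(propan-2-yl)silyloxy]benzaldehyde, via aryllithium 9 (not isolated), via arylcopper 10 (not isolated), via prenylated dimethyl acetal 11 (not isolated)
Conditions: n-BuLi (1.05 equiv), THF, −78 °C; CuBr·SMe2 (1.1 equiv), −78 to −40 °C; 2 (1.5 equiv), −78 to 0 °C; then 1 M HCl, THF, rt
Reagents that add atoms: water, O
Why: bromine–lithium exchange followed by transmetalation gives an arylcopper that should substitute the allylic bromide at its unhindered primary carbon (copper-mediated allylic substitution, linear prenyl product), and the dimethyl acetal is then hydrolysed by dilute acid that leaves the aryl silyl ether and the trisubstituted alkene intact.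

Step 6
Reactants: 12 4-methoxy-3-(3-methylbut-2-enyl)-5-[tri(propan-2-yl)silyloxy]benzaldehyde
Product: 13 [5-(2,2-dibromoethenyl)-2-methoxy-3-(3-methylbut-2-enyl)phenoxy]tri(propan-2-yl)silane
Conditions: CBr4 (2 equiv), PPh3 (4 equiv), CH2Cl2, 0 °C
Reagents that add atoms: tetrabromomethane, BrC(Br)(Br)Br
Why: first stage of the Corey–Fuchs homologation, a Wittig-type olefination of the aldehyde by the dibromomethylene ylide formed from PPh3 and CBr4.

Step 7
Reactants: 13 [5-(2,2-dibromoethenyl)-2-methoxy-3-(3-methylbut-2-enyl)phenoxy]tri(propan-2-yl)silane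
Product: 15 3-Ar-prop-2-ynoic acid, via alkynyllithium 14 (not isolated)
Conditions: n-BuLi (2.2 equiv), THF, −78 °C; CO2 (gas), −78 °C to rt; 1 M HCl to pH 2–3, 0 °C
Reagents that add atoms: carbon dioxide, O=C=O
Why: second stage of the Corey–Fuchs sequence, in which bromine–lithium exchange and loss of LiBr with 1,2-shift give the alkyne, the second equivalent of n-BuLi lithiates it, and the acetylide is carboxylated.

Step 8
Reactants: 15 3-Ar-prop-2-ynoic acid; 4 methyl 7-methyl-3-oxooct-6-enoate
Product: 17 methyl 2-(3-Ar-prop-2-ynoyl)-7-methyl-3-oxooct-6-enoate, via acid chloride 16 (not isolated)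
Conditions: 15, 1-chloro-N,N,2-trimethylprop-1-en-1-amine (1.1 equiv), CH2Cl2, 0 °C to rt; then 4 (1.1 equiv), MgCl2 (1.1 equiv), pyridine (2.2 equiv), CH2Cl2, 0 °C to rt; cold 1 M HCl; used crude
Reagents that add atoms: none
Why: the chloroenamine makes the acid chloride without free HCl (no hydrochlorination of alkyne or alkenes), and the magnesium chelate of the β-keto ester is then acylated at its central carbon (magnesium-mediated soft-enolization C-acylation), the product chelate protecting against O-acylation and a second acylation.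

Step 9
Reactants: 17 methyl 2-(3-Ar-prop-2-ynoyl)-7-methyl-3-oxooct-6-enoate
Product: 18 methyl 6-Ar-2-(4-methylpent-3-enyl)-4-oxo-4H-pyran-3-carboxylate
Conditions: DBU (0.2 equiv), MeCN, 0 °C to rt
Reagents that add atoms: none
Why: the enol oxygen of the alkyl ketone adds to the aryl-bearing alkyne carbon in a 6-endo-dig oxa-Michael cyclization, the classical closure of C-propioloylated β-keto esters to 4-pyranone-3-carboxylates, and the conjugated pyranone should be favoured over the 5-exo-dig furanone and over closure through the less nucleophilic ester oxygen.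

Step 10
Reactants: 18 methyl 6-Ar-2-(4-methylpent-3-enyl)-4-oxo-4H-pyran-3-carboxylate; 19 N-methoxy-N-methylacetamide
Product: 22 2-Ar-5,7-dihydroxy-8-(3-methylbut-2-enyl)-4H-chromen-4-one, via lateral lithium anion 20 (not isolated), via methyl ketone 21 (not isolated)
Conditions: LiN(SiMe3)2 (1.1 equiv), THF, −78 °C; 19 (1.1 equiv), −78 °C to rt; then LiN(i-Pr)2 (3 equiv), −78 to 0 °C; cold 1 M HCl to pH 4–5
Reagents that add atoms: none
Why: Proposed new method: the side-chain CH2 on C2 of 18 is vinylogous to both the C4 ketone and the C3 ester, so LiN(SiMe3)2 should give the extended enolate 20, which the Weinreb amide acylates at the lateral carbon (C8–C7 bond); once the chelate collapses on warming the ketone 21 is held as its enolate, LiN(i-Pr)2 removes a proton from the acetyl methyl group, and this dianion attacks the neighbouring ester (C6–C5 bond) with loss of methoxide, after which tautomerization gives the aromatic 5,7-diol. The closest known reactions are the acylation of ortho-toluate lateral anions followed by Claisen closure to naphthalene-1,3-diols and the lateral metalation of 2-alkyl-4-pyranones, the pyranone ester here serving as a vinylogous toluate. Ring A closes by a 6-exo-trig Claisen (Dieckmann-type) condensation that aromatization to the diphenoxide makes irreversible. No stereocentre is formed, and the racemic CH of 21 becomes the sp2 carbon C8. The step needs closure through carbon and not through the enolate oxygen (enol lactone), which the excess of strong base should secure by forming the methyl carbanion, and it needs ester and side chain cis, which the ring C2=C3 bond guarantees. The prenyl group is on the lateral carbon from the start and so can only end at C8, never at C6.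

Step 11
Reactants: 22 2-Ar-5,7-dihydroxy-8-(3-methylbut-2-enyl)-4H-chromen-4-one
Product: 23 5,7-dihydroxy-2-[3-hydroxy-4-methoxy-5-(3-methylbut-2-enyl)phenyl]-8-(3-methylbut-2-enyl)-4H-chromen-4-one (target CNP0221799.0)
Conditions: Bu4NF (1.2 equiv), AcOH (1.2 equiv), THF, 0 °C to rt
Reagents that add atoms: none
Why: fluoride-induced cleavage of the aryl silyl ether, driven by the Si–F bond, with AcOH buffering so that the free phenols and both prenyl groups see neither strong base nor acid.

Compound list
1 | methyl acetoacetate | COC(=O)CC(C)=O | starting material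
2 | prenyl bromide (1-bromo-3-methylbut-2-ene) | CC(C)=CCBr | starting material
3 | sodium lithium dianion of methyl acetoacetate | [Na+].[Li+].COC([O-])=CC(=C)[O-] | intermediate
4 | methyl 7-methyl-3-oxooct-6-enoate | COC(=O)CC(=O)CCC=C(C)C | intermediate
5 | 3-bromo-4,5-dihydroxybenzaldehyde | O=Cc1cc(O)c(O)c(Br)c1 | starting material
6 | 3-bromo-5-hydroxy-4-methoxybenzaldehyde | COc1c(O)cc(C=O)cc1Br | intermediate
7 | 3-bromo-4-methoxy-5-[tri(propan-2-yl)silyloxy]benzaldehyde | COc1c(O[Si](C(C)C)(C(C)C)C(C)C)cc(C=O)cc1Br | intermediate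
8 | [3-bromo-5-(dimethoxymethyl)-2-methoxyphenoxy]tri(propan-2-yl)silane | COc1c(O[Si](C(C)C)(C(C)C)C(C)C)cc(C(OC)OC)cc1Br | intermediate
9 | aryllithium from 8 (lithium in place of bromine) | COc1c(O[Si](C(C)C)(C(C)C)C(C)C)cc(C(OC)OC)cc1[Li] | intermediate
10 | arylcopper from 9 (copper in place of lithium) | COc1c(O[Si](C(C)C)(C(C)C)C(C)C)cc(C(OC)OC)cc1[Cu] | intermediate
11 | [5-(dimethoxymethyl)-2-methoxy-3-(3-methylbut-2-enyl)phenoxy]tri(propan-2-yl)silane | COc1c(O[Si](C(C)C)(C(C)C)C(C)C)cc(C(OC)OC)cc1CC=C(C)C | intermediate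
12 | 4-methoxy-3-(3-methylbut-2-enyl)-5-[tri(propan-2-yl)silyloxy]benzaldehyde | COc1c(O[Si](C(C)C)(C(C)C)C(C)C)cc(C=O)cc1CC=C(C)C | intermediate
13 | [5-(2,2-dibromoethenyl)-2-methoxy-3-(3-methylbut-2-enyl)phenoxy]tri(propan-2-yl)silane | COc1c(O[Si](C(C)C)(C(C)C)C(C)C)cc(C=C(Br)Br)cc1CC=C(C)C | intermediate
14 | alkynyllithium, Ar–C≡C–Li | COc1c(O[Si](C(C)C)(C(C)C)C(C)C)cc(C#C[Li])cc1CC=C(C)C | intermediate
15 | 3-{4-methoxy-3-(3-methylbut-2-enyl)-5-[tri(propan-2-yl)silyloxy]phenyl}prop-2-ynoic acid | COc1c(O[Si](C(C)C)(C(C)C)C(C)C)cc(C#CC(=O)O)cc1CC=C(C)C | intermediate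
16 | 3-{4-methoxy-3-(3-methylbut-2-enyl)-5-[tri(propan-2-yl)silyloxy]phenyl}prop-2-ynoyl chloride | COc1c(O[Si](C(C)C)(C(C)C)C(C)C)cc(C#CC(=O)Cl)cc1CC=C(C)C | intermediate
17 | methyl 2-(3-{4-methoxy-3-(3-methylbut-2-enyl)-5-[tri(propan-2-yl)silyloxy]phenyl}prop-2-ynoyl)-7-methyl-3-oxooct-6-enoate (drawn as the triketo tautomer; largely enolized, C2 not configurationally stable) | COC(=O)C(C(=O)CCC=C(C)C)C(=O)C#Cc1cc(O[Si](C(C)C)(C(C)C)C(C)C)c(OC)c(CC=C(C)C)c1 | intermediate
18 | methyl 6-{4-methoxy-3-(3-methylbut-2-enyl)-5-[tri(propan-2-yl)silyloxy]phenyl}-2-(4-methylpent-3-enyl)-4-oxo-4H-pyran-3-carboxylate | COC(=O)c1c(CCC=C(C)C)oc(-c2cc(O[Si](C(C)C)(C(C)C)C(C)C)c(OC)c(CC=C(C)C)c2)cc1=O | intermediate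
19 | N-methoxy-N-methylacetamide | CC(=O)N(C)OC | starting material
20 | lateral lithium anion of 18 (lithium on the side-chain carbon bonded to C2 of the pyranone; delocalized extended enolate) | COC(=O)c1c(C([Li])CC=C(C)C)oc(-c2cc(O[Si](C(C)C)(C(C)C)C(C)C)c(OC)c(CC=C(C)C)c2)cc1=O | intermediate
21 | methyl 6-{4-methoxy-3-(3-methylbut-2-enyl)-5-[tri(propan-2-yl)silyloxy]phenyl}-2-(6-methyl-2-oxohept-5-en-3-yl)-4-oxo-4H-pyran-3-carboxylate (racemic at the side-chain CH; present as its lithium enolate) | COC(=O)c1c(C(CC=C(C)C)C(C)=O)oc(-c2cc(O[Si](C(C)C)(C(C)C)C(C)C)c(OC)c(CC=C(C)C)c2)cc1=O | intermediate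
22 | 5,7-dihydroxy-2-{4-methoxy-3-(3-methylbut-2-enyl)-5-[tri(propan-2-yl)silyloxy]phenyl}-8-(3-methylbut-2-enyl)-4H-chromen-4-one | COc1c(O[Si](C(C)C)(C(C)C)C(C)C)cc(-c2cc(=O)c3c(O)cc(O)c(CC=C(C)C)c3o2)cc1CC=C(C)C | intermediate
23 | 5,7-dihydroxy-2-[3-hydroxy-4-methoxy-5-(3-methylbut-2-enyl)phenyl]-8-(3-methylbut-2-enyl)-4H-chromen-4-one (CNP0221799.0; no stereocentre) | COc1c(O)cc(-c2cc(=O)c3c(O)cc(O)c(CC=C(C)C)c3o2)cc1CC=C(C)C | target

Total step count: 11.
Longest linear sequence: 10 steps (5 to 23, steps 2–11); step 1 is a one-step side branch.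

Steps most likely to fail

1. Step 10. The extended enolate may be too stabilized to attack the Weinreb amide, the chelate may not collapse in the flask, the ketone enolate may close through oxygen to an enol lactone, or the amide base may add to the pyranone. The fallback uses known chemistry and brings ring A in preformed; it sets out from aldehyde 12 (and prenyl bromide 2) and comes back at target 23. Bought 2,4,6-trihydroxyacetophenone is C-prenylated with 2 in aqueous KOH to 1-[2,4,6-trihydroxy-3-(3-methylbut-2-enyl)phenyl]ethanone F1. MOMCl and i-Pr2NEt should protect the 4-OH and the less hindered 6-OH to give 1-[2-hydroxy-4,6-bis(methoxymethoxy)-3-(3-methylbut-2-enyl)phenyl]ethanone F2. Claisen–Schmidt condensation of F2 with 12 (KOH, EtOH, rt), in which hydroxide is also expected to cleave the aryl silyl ether, should give (E)-1-[2-hydroxy-4,6-bis(methoxymethoxy)-3-(3-methylbut-2-enyl)phenyl]-3-[3-hydroxy-4-methoxy-5-(3-methylbut-2-enyl)phenyl]prop-2-en-1-one F3. Oxidative cyclization with catalytic I2 in DMSO closes ring C through the only free ortho hydroxyl, which sits next to the prenyl group, to 2-[3-hydroxy-4-methoxy-5-(3-methylbut-2-enyl)phenyl]-5,7-bis(methoxymethoxy)-8-(3-methylbut-2-enyl)-4H-chromen-4-one F4. Dilute HCl in MeOH then removes both methoxymethyl groups to give 23. This path depends on discriminating the two ortho hydroxyls in the protection step, which is the weakness the annulation avoids.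

2. Step 8. The ynoyl chloride may be consumed by conjugate addition of chloride, pyridine or the enolate to its activated triple bond, or by O-acylation, before C-acylation takes place. The fallback exchanges the roles of the partners so that no ynoyl electrophile is needed; it sets out from dibromoalkene 13 and comes back at tricarbonyl 17. Alkynyllithium 14 is generated as in step 7 and quenched with DMF to give 3-{4-methoxy-3-(3-methylbut-2-enyl)-5-[tri(propan-2-yl)silyloxy]phenyl}prop-2-ynal F5. Aldol addition of the lithium enolate of methyl acetate (LiN(i-Pr)2, THF, −78 °C) gives racemic methyl 3-hydroxy-5-{4-methoxy-3-(3-methylbut-2-enyl)-5-[tri(propan-2-yl)silyloxy]phenyl}pent-4-ynoate F6. Dess–Martin periodinane oxidizes it to methyl 5-{4-methoxy-3-(3-methylbut-2-enyl)-5-[tri(propan-2-yl)silyloxy]phenyl}-3-oxopent-4-ynoate F7. Magnesium-mediated C-acylation of F7 (MgCl2, pyridine, CH2Cl2) with 5-methylhex-4-enoyl chloride F8, made from bought 5-methylhex-4-enoic acid and oxalyl chloride, delivers 17, and step 9 follows unchanged.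

3. Step 5. The arylcopper may attack the tertiary terminus of the allylic bromide (reverse-prenyl product), or the aryl metal may be quenched by adventitious protons before it couples. The fallback replaces the organocopper substitution by a palladium-catalysed Stille coupling; it sets out from bromo aldehyde 7 and comes back at aldehyde 12. Compound 7 is heated with bought tributyl(3-methylbut-2-enyl)stannane and Pd(PPh3)4 (zerovalent palladium) in DMF at 90 °C; reductive elimination at the less hindered allyl terminus should give the linear prenyl arene 12 directly, with the free aldehyde and the silyl ether tolerated, so acetal 8 is not needed. No new compound arises on this path (none, F0).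

Further compounds
F1 | step 10 | 1-[2,4,6-trihydroxy-3-(3-methylbut-2-enyl)phenyl]ethanone | CC(=O)c1c(O)cc(O)c(CC=C(C)C)c1O
F2 | step 10 | 1-[2-hydroxy-4,6-bis(methoxymethoxy)-3-(3-methylbut-2-enyl)phenyl]ethanone | CC(=O)c1c(OCOC)cc(OCOC)c(CC=C(C)C)c1O
F3 | step 10 | (E)-1-[2-hydroxy-4,6-bis(methoxymethoxy)-3-(3-methylbut-2-enyl)phenyl]-3-[3-hydroxy-4-methoxy-5-(3-methylbut-2-enyl)phenyl]prop-2-en-1-one | COCOc1cc(OCOC)c(C(=O)/C=C/c2cc(O)c(OC)c(CC=C(C)C)c2)c(O)c1CC=C(C)C
F4 | step 10 | 2-[3-hydroxy-4-methoxy-5-(3-methylbut-2-enyl)phenyl]-5,7-bis(methoxymethoxy)-8-(3-methylbut-2-enyl)-4H-chromen-4-one | COCOc1cc(OCOC)c2c(=O)cc(-c3cc(O)c(OC)c(CC=C(C)C)c3)oc2c1CC=C(C)C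
F5 | step 8 | 3-{4-methoxy-3-(3-methylbut-2-enyl)-5-[tri(propan-2-yl)silyloxy]phenyl}prop-2-ynal | COc1c(O[Si](C(C)C)(C(C)C)C(C)C)cc(C#CC=O)cc1CC=C(C)C
F6 | step 8 | methyl 3-hydroxy-5-{4-methoxy-3-(3-methylbut-2-enyl)-5-[tri(propan-2-yl)silyloxy]phenyl}pent-4-ynoate (racemic) | COC(=O)CC(O)C#Cc1cc(O[Si](C(C)C)(C(C)C)C(C)C)c(OC)c(CC=C(C)C)c1
F7 | step 8 | methyl 5-{4-methoxy-3-(3-methylbut-2-enyl)-5-[tri(propan-2-yl)silyloxy]phenyl}-3-oxopent-4-ynoate | COC(=O)CC(=O)C#Cc1cc(O[Si](C(C)C)(C(C)C)C(C)C)c(OC)c(CC=C(C)C)c1
F8 | step 8 | 5-methylhex-4-enoyl chloride | CC(C)=CCCC(=O)Cl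
F0 | step 5 | none | none
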